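**Strategy.** Everything rests on cutting the O1–C8a bond of the pyranone ring C. In the target the C4 ketone hangs from C4a, and both ring-A neighbours of C4a (C5 and C8a) carry oxygen. The route therefore builds ring A as a fully substituted arene in which C8a bears bromine and O5 is an acetal, so only C8a can receive the ring oxygen. The precursor is the chelated enol of an α-formyl deoxybenzoin: a 2-bromoaryl ketone that already holds the 8-methoxy, 6-prenyl and 2,4,5-trimethoxyphenyl groups. One copper-catalysed intramolecular O-arylation closes ring C and fixes the substitution pattern; acid then removes two MOM groups.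

Key step: step 10

Remark on stereochemistry: the target has no stereocentre and no stereogenic double bond, so it is one achiral compound and no enantiocontrol is needed.

Remarks on the design:
- In 5-bromovanillin the free hydroxyl, not the methoxy group, lies next to bromine. Steps 1 and 2 move the methyl group to that oxygen; otherwise the methoxy group would end at C7 instead of C8.
- A bromoarene is not metalated cleanly between two MOM ethers: alkyllithiums exchange the bromide and lithium amides deprotonate beside bromine. The prenyl position is therefore marked with iodine and addressed by iodine–magnesium exchange. The amide-base metalation beside bromine is used only where it is wanted, for the acyl group.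

**Route**

Step 1
Reactants: 1 5-bromovanillin
Product: 2 3-bromo-4,5-dihydroxybenzaldehyde
Conditions: AlCl3, pyridine, CH2Cl2, reflux; aq. HCl
Reagents that add atoms: none
Why: Lewis-acid O-demethylation of a guaiacol: aluminium chelates the ortho-hydroxy methyl ether and chloride removes the methyl group, while the aldehyde and the bromide are inert.

Step 2
Reactants: 2 3-bromo-4,5-dihydroxybenzaldehyde
Product: 3 3-bromo-5-hydroxy-4-methoxybenzaldehyde
Conditions: MeI (1.05 equiv), Li2CO3, DMF, 40 °C
Reagents that add atoms: iodomethane, CI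
Why: Williamson ether synthesis under a weak base: the 4-OH (para to CHO, ortho to Br) is the more acidic one, so only its phenoxide should form and be methylated, as known for protocatechualdehydes.

Step 3
Reactants: 3 3-bromo-5-hydroxy-4-methoxybenzaldehyde
Product: 5 5-bromo-4-methoxybenzene-1,3-diol, via aryl formate 4 (not isolated)
Conditions: mCPBA, CH2Cl2, 0 °C to rt; then MeOH, cat. HCl, rt
Reagents that add atoms: 3-chloroperoxybenzoic acid, O=C(OO)c1cccc(Cl)c1
Why: Baeyer–Villiger (Dakin-type) oxidation: the aryl group with its para methoxy group migrates in preference to hydrogen, and the labile aryl formate is methanolysed to the phenol.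

Step 4
Reactants: 5 5-bromo-4-methoxybenzene-1,3-diol
Product: 6 5-bromo-2-iodo-4-methoxybenzene-1,3-diol
Conditions: I2 (1.0 equiv), NaHCO3, THF/H2O, 0 °C
Reagents that add atoms: iodine, II
Why: Electrophilic aromatic iodination: under bicarbonate, resorcinols are iodinated at the carbon between the two hydroxyls (known for resorcinol itself), and the only other open position is hindered and deactivated by the neighbouring bromine.

Step 5
Reactants: 6 5-bromo-2-iodo-4-methoxybenzene-1,3-diol
Product: 7 1-bromo-4-iodo-2-methoxy-3,5-bis(methoxymethoxy)benzene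
Conditions: NaH, MOMCl, DMF, 0 °C to rt
Reagents that add atoms: chloromethyl methyl ether, COCCl
Why: Williamson alkylation of both phenoxides gives the bis-MOM ether, which tolerates the organometallic steps and the basic key step.

Step 6
Reactants: 7 1-bromo-4-iodo-2-methoxy-3,5-bis(methoxymethoxy)benzene; 8 prenyl bromide
Product: 10 1-bromo-2-methoxy-3,5-bis(methoxymethoxy)-4-(3-methylbut-2-en-1-yl)benzene, via arylmagnesium chloride 9 (not isolated)
Conditions: i-PrMgCl·LiCl, THF, −30 °C; then CuI (10 mol %), 8, −30 to 0 °C
Reagents that add atoms: none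
Why: Iodine–magnesium exchange is far faster at the C–I bond flanked by two coordinating MOM ethers than at C–Br, and copper-catalysed allylic substitution of the aryl Grignard reagent at the unhindered primary carbon of prenyl bromide should give the linear prenyl arene.

Step 7
Reactants: 11 2,4,5-trimethoxyphenylacetic acid
Product: 13 N-methoxy-N-methyl-2-(2,4,5-trimethoxyphenyl)acetamide, via acyl imidazole 12 (not isolated)
Conditions: CDI, CH2Cl2, rt; then MeNH(OMe)·HCl, rt
Reagents that add atoms: N,O-dimethylhydroxylamine hydrochloride, CNOC.Cl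
Why: Carboxyl activation as the acyl imidazole followed by aminolysis is the standard preparation of a Weinreb amide.

Step 8
Reactants: 10 1-bromo-2-methoxy-3,5-bis(methoxymethoxy)-4-(3-methylbut-2-en-1-yl)benzene; 13 N-methoxy-N-methyl-2-(2,4,5-trimethoxyphenyl)acetamide
Product: 16 1-[2-bromo-3-methoxy-4,6-bis(methoxymethoxy)-5-(3-methylbut-2-en-1-yl)phenyl]-2-(2,4,5-trimethoxyphenyl)ethan-1-one, via aryllithium 14 (not isolated), via lithium hemiaminal adduct 15 (not isolated)
Conditions: LDA (1.05 equiv), THF, −78 °C; then 13, −78 °C; AcOH quench at −78 °C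
Reagents that add atoms: none
Why: Directed ortho-metalation followed by Weinreb ketone synthesis: the only ring hydrogen of 10 lies between bromine and a MOM ether, the site a lithium amide deprotonates in a bromoarene without bromine–lithium exchange, and at −78 °C the aryllithium should be acylated once by 13 because the chelated adduct collapses to the ketone only on quench.

Step 9
Reactants: 16 1-[2-bromo-3-methoxy-4,6-bis(methoxymethoxy)-5-(3-methylbut-2-en-1-yl)phenyl]-2-(2,4,5-trimethoxyphenyl)ethan-1-one
Product: 18 (2Z)-1-[2-bromo-3-methoxy-4,6-bis(methoxymethoxy)-5-(3-methylbut-2-en-1-yl)phenyl]-3-hydroxy-2-(2,4,5-trimethoxyphenyl)prop-2-en-1-one (chelated enol), via sodium enolate 17 (not isolated)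
Conditions: NaH, HCO2Et, THF, 0 °C to rt; AcOH, 0 °C
Reagents that add atoms: ethyl formate, CCOC=O
Why: Crossed Claisen condensation (C-formylation) of the acidic benzylic methylene with a non-enolisable formate, driven by deprotonation of the 1,3-dicarbonyl product; neutralisation gives the hydrogen-bonded Z-enol.

Step 10
Reactants: 18 (2Z)-1-[2-bromo-3-methoxy-4,6-bis(methoxymethoxy)-5-(3-methylbut-2-en-1-yl)phenyl]-3-hydroxy-2-(2,4,5-trimethoxyphenyl)prop-2-en-1-one
Product: 19 8-methoxy-5,7-bis(methoxymethoxy)-6-(3-methylbut-2-en-1-yl)-3-(2,4,5-trimethoxyphenyl)-4H-chromen-4-one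
Conditions: CuI (10 mol %), 1,10-phenanthroline (20 mol %), Cs2CO3, anhydrous DMF, 80 °C, Ar
Reagents that add atoms: none
Why: After deprotonation by carbonate the enolate binds copper(I) through oxygen; oxidative addition of the neighbouring C8a–Br bond, which the ortho acyl group polarises, and C–O bond-forming reductive elimination then deliver the chromone and return copper(I). The closest known reaction is the copper-catalysed intramolecular O-arylation of 1-(2-haloaryl)-1,3-dicarbonyl compounds to chromones and flavones. The pyranone closes as a six-membered ring by attack of the enol oxygen on the ipso carbon C8a (formally 6-exo-trig, bromide leaving outside the new ring), and the Z enolate already holds that oxygen cis to the aroyl group. No stereocentre is formed. The step needs O- over C-arylation and C8a over C5 as the oxygen-bearing ring atom: C-arylation would give a four-membered ring, only C8a carries a leaving group, and O5 is an inert MOM ether, so the 8-methoxy-6-prenyl chromone is the only one that can form. Neither the prenyl double bond nor the acetal protecting groups should react under carbonate in DMF.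

Step 11
Reactants: 19 8-methoxy-5,7-bis(methoxymethoxy)-6-(3-methylbut-2-en-1-yl)-3-(2,4,5-trimethoxyphenyl)-4H-chromen-4-one
Product: 20 6-prenylisocaviunin (5,7-dihydroxy-8-methoxy-6-(3-methylbut-2-en-1-yl)-3-(2,4,5-trimethoxyphenyl)-4H-chromen-4-one)
Conditions: 3 M aq. HCl, MeOH, 45 °C
Reagents that add atoms: none
Why: Acid-catalysed acetal cleavage (transacetalisation to dimethoxymethane) frees both phenols; at moderate temperature protonation of the prenyl alkene and cyclisation onto a neighbouring phenol should stay slow, as in deprotections of other MOM-protected prenylated isoflavones.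

**Compound list**

1 | 5-bromovanillin (3-bromo-4-hydroxy-5-methoxybenzaldehyde) | COc1cc(C=O)cc(Br)c1O | starting material
2 | 3-bromo-4,5-dihydroxybenzaldehyde | O=Cc1cc(O)c(O)c(Br)c1 | intermediate
3 | 3-bromo-5-hydroxy-4-methoxybenzaldehyde | O=Cc1cc(O)c(OC)c(Br)c1 | intermediate
4 | 3-bromo-5-hydroxy-4-methoxyphenyl formate (aryl formate, not isolated) | O=COc1cc(O)c(OC)c(Br)c1 | intermediate
5 | 5-bromo-4-methoxybenzene-1,3-diol | Oc1cc(O)c(OC)c(Br)c1 | intermediate
6 | 5-bromo-2-iodo-4-methoxybenzene-1,3-diol | Oc1cc(Br)c(OC)c(O)c1I | intermediate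
7 | 1-bromo-4-iodo-2-methoxy-3,5-bis(methoxymethoxy)benzene | COCOc1cc(Br)c(OC)c(OCOC)c1I | intermediate
8 | prenyl bromide (1-bromo-3-methylbut-2-ene) | CC(C)=CCBr | starting material
9 | [4-bromo-3-methoxy-2,6-bis(methoxymethoxy)phenyl]magnesium chloride (arylmagnesium chloride, not isolated) | COCOc1cc(Br)c(OC)c(OCOC)c1[Mg]Cl | intermediate
10 | 1-bromo-2-methoxy-3,5-bis(methoxymethoxy)-4-(3-methylbut-2-en-1-yl)benzene | COCOc1cc(Br)c(OC)c(OCOC)c1CC=C(C)C | intermediate
11 | 2,4,5-trimethoxyphenylacetic acid | COc1cc(OC)c(CC(=O)O)cc1OC | starting material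
12 | 1-(imidazol-1-yl)-2-(2,4,5-trimethoxyphenyl)ethan-1-one (acyl imidazole, not isolated) | COc1cc(OC)c(CC(=O)n2ccnc2)cc1OC | intermediate
13 | N-methoxy-N-methyl-2-(2,4,5-trimethoxyphenyl)acetamide | COc1cc(OC)c(CC(=O)N(C)OC)cc1OC | intermediate
14 | [2-bromo-3-methoxy-4,6-bis(methoxymethoxy)-5-(3-methylbut-2-en-1-yl)phenyl]lithium (aryllithium, not isolated) | COCOc1c([Li])c(Br)c(OC)c(OCOC)c1CC=C(C)C | intermediate
15 | lithium 1-[2-bromo-3-methoxy-4,6-bis(methoxymethoxy)-5-(3-methylbut-2-en-1-yl)phenyl]-1-[methoxy(methyl)amino]-2-(2,4,5-trimethoxyphenyl)ethan-1-olate (lithium hemiaminal adduct, racemic, centre lost on quench, not isolated) | [Li]OC(Cc1cc(OC)c(OC)cc1OC)(N(C)OC)c1c(Br)c(OC)c(OCOC)c(CC=C(C)C)c1OCOC | intermediate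
16 | 1-[2-bromo-3-methoxy-4,6-bis(methoxymethoxy)-5-(3-methylbut-2-en-1-yl)phenyl]-2-(2,4,5-trimethoxyphenyl)ethan-1-one | O=C(Cc1cc(OC)c(OC)cc1OC)c1c(Br)c(OC)c(OCOC)c(CC=C(C)C)c1OCOC | intermediate
17 | sodium (1Z)-3-[2-bromo-3-methoxy-4,6-bis(methoxymethoxy)-5-(3-methylbut-2-en-1-yl)phenyl]-3-oxo-2-(2,4,5-trimethoxyphenyl)prop-1-en-1-olate (sodium enolate, not isolated) | [Na+].[O-]/C=C(/c1cc(OC)c(OC)cc1OC)C(=O)c1c(Br)c(OC)c(OCOC)c(CC=C(C)C)c1OCOC | intermediate
18 | (2Z)-1-[2-bromo-3-methoxy-4,6-bis(methoxymethoxy)-5-(3-methylbut-2-en-1-yl)phenyl]-3-hydroxy-2-(2,4,5-trimethoxyphenyl)prop-2-en-1-one | O/C=C(/c1cc(OC)c(OC)cc1OC)C(=O)c1c(Br)c(OC)c(OCOC)c(CC=C(C)C)c1OCOC | intermediate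
19 | 8-methoxy-5,7-bis(methoxymethoxy)-6-(3-methylbut-2-en-1-yl)-3-(2,4,5-trimethoxyphenyl)-4H-chromen-4-one | O=c1c(-c2cc(OC)c(OC)cc2OC)coc2c(OC)c(OCOC)c(CC=C(C)C)c(OCOC)c12 | intermediate
20 | 6-prenylisocaviunin (5,7-dihydroxy-8-methoxy-6-(3-methylbut-2-en-1-yl)-3-(2,4,5-trimethoxyphenyl)-4H-chromen-4-one) | COc1cc(OC)c(-c2coc3c(OC)c(O)c(CC=C(C)C)c(O)c3c2=O)cc1OC | target

**Step count**

Total: 11 steps. Longest linear sequence: 10 steps (steps 1–6 and 8–11, from 1 to 20); step 7 is a one-step side branch.

**Steps most likely to fail**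

1. Step 8. The ortho-bromoaryllithium may lose lithium bromide to an aryne before it is acylated, or the hindered aryllithium may take a proton from the acidic methylene of the Weinreb amide and return 10. The fallback reverses the roles so that ring A is the electrophile and no basic aryl anion meets an enolisable partner. It sets out from 10: the same lithiation is quenched within minutes at −78 °C with DMF, a fast and non-enolisable trap, to give 2-bromo-3-methoxy-4,6-bis(methoxymethoxy)-5-(3-methylbut-2-en-1-yl)benzaldehyde F1. Acid 11 is esterified (MeOH, cat. H2SO4) to methyl 2,4,5-trimethoxyphenylacetate F2. Its lithium enolate (LDA, THF, −78 °C) adds to F1 in an aldol reaction to give the β-hydroxy ester F3 as a diastereomer mixture, which does not matter because both centres are removed. Dess–Martin oxidation gives the β-keto ester F4, and Krapcho dealkoxycarbonylation (LiCl, wet DMSO, 120 °C) comes back to the route at 16.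

2. Step 10. Oxidative addition at the doubly ortho-substituted C8a–Br bond may be slow, and base-induced deformylation of the β-keto aldehyde back to the deoxybenzoin may then win. The fallback turns the bromide into the phenol first and closes the ring by condensation. It sets out from 16: palladium-catalysed hydroxylation (Pd2(dba)3, t-BuXPhos, KOH, dioxane/H2O, 90 °C) gives the 2-hydroxy deoxybenzoin F5. Heating with DMF dimethyl acetal forms the enaminone F6, which cyclises by conjugate addition of the phenol and loss of dimethylamine, coming back to the route at 19. The regiochemistry stays fixed because the only free phenol sits where the bromide was and O5 is still a MOM ether.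

3. Step 4. Iodination may go to the other open position, go twice, or be accompanied by oxidation of the electron-rich diol. The fallback iodinates before the Baeyer–Villiger step, where a single phenol has only one free ortho position. It sets out from 3: ICl and pyridine in CH2Cl2 (isovanillin is halogenated in the same way between OH and CHO) give 5-bromo-3-hydroxy-2-iodo-4-methoxybenzaldehyde F7. Oxidation with H2O2 and catalytic diphenyl diselenide, which spares the aryl iodide, gives the aryl formate F8, and acidic methanolysis comes back to the route at 6.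

**Further compounds**

F1 | step 8 | 2-bromo-3-methoxy-4,6-bis(methoxymethoxy)-5-(3-methylbut-2-en-1-yl)benzaldehyde | O=Cc1c(Br)c(OC)c(OCOC)c(CC=C(C)C)c1OCOC
F2 | step 8 | methyl 2,4,5-trimethoxyphenylacetate | COC(=O)Cc1cc(OC)c(OC)cc1OC
F3 | step 8 | methyl 3-[2-bromo-3-methoxy-4,6-bis(methoxymethoxy)-5-(3-methylbut-2-en-1-yl)phenyl]-3-hydroxy-2-(2,4,5-trimethoxyphenyl)propanoate (racemic diastereomer mixture) | COC(=O)C(c1cc(OC)c(OC)cc1OC)C(O)c1c(Br)c(OC)c(OCOC)c(CC=C(C)C)c1OCOC
F4 | step 8 | methyl 3-[2-bromo-3-methoxy-4,6-bis(methoxymethoxy)-5-(3-methylbut-2-en-1-yl)phenyl]-3-oxo-2-(2,4,5-trimethoxyphenyl)propanoate (racemic) | COC(=O)C(c1cc(OC)c(OC)cc1OC)C(=O)c1c(Br)c(OC)c(OCOC)c(CC=C(C)C)c1OCOC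
F5 | step 10 | 1-[2-hydroxy-3-methoxy-4,6-bis(methoxymethoxy)-5-(3-methylbut-2-en-1-yl)phenyl]-2-(2,4,5-trimethoxyphenyl)ethan-1-one | O=C(Cc1cc(OC)c(OC)cc1OC)c1c(O)c(OC)c(OCOC)c(CC=C(C)C)c1OCOC
F6 | step 10 | 3-(dimethylamino)-1-[2-hydroxy-3-methoxy-4,6-bis(methoxymethoxy)-5-(3-methylbut-2-en-1-yl)phenyl]-2-(2,4,5-trimethoxyphenyl)prop-2-en-1-one (alkene geometry not controlled) | CN(C)C=C(c1cc(OC)c(OC)cc1OC)C(=O)c1c(O)c(OC)c(OCOC)c(CC=C(C)C)c1OCOC
F7 | step 4 | 5-bromo-3-hydroxy-2-iodo-4-methoxybenzaldehyde | O=Cc1cc(Br)c(OC)c(O)c1I
F8 | step 4 | 5-bromo-3-hydroxy-2-iodo-4-methoxyphenyl formate | O=COc1cc(Br)c(OC)c(O)c1I
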